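**Retrosynthetic overview**
1. 16 ⇒ 15 (one-pot alkene hydrogenation and O-debenzylation) ⇒ 13 + 1-dodecene 14 (cross-metathesis builds C4–C15).
2. 13 ⇒ arylacetaldehyde 9 + the allyl unit of 10: asymmetric allylboration forms the C2–C3 bond and sets the S carbinol centre.
3. 9 ⇒ alcohol 8 ⇒ styrene 6 ⇒ aldehyde 3 ⇒ phenol 2 ⇒ 3,5-dimethoxybenzaldehyde 1 (one-carbon homologation; benzyl protects the phenol).
4. No ring is formed: the benzene ring is carried intact from 1.

Assumption: the SMILES stereodescriptor is read as S, so the target is (S)-1-(3-hydroxy-5-methoxyphenyl)pentadecan-2-ol; alkene 15 is carried as an E/Z mixture and drawn as its major E isomer.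

**Route**

Step 1
Reactants: 1 3,5-dimethoxybenzaldehyde
Product: 2 3-hydroxy-5-methoxybenzaldehyde
Conditions: NaSEt (2.5 equiv), DMF, 150 °C, 1 h; then 1 M HCl
Reagents that add atoms: none
Why: Thiolate SN2 cleavage of an aryl methyl ether stops after one methyl because the phenoxide formed deactivates the ring toward a second demethylation, and the aldehyde is engaged only reversibly by the thiolate.

Step 2
Reactants: 2 3-hydroxy-5-methoxybenzaldehyde
Product: 3 3-(benzyloxy)-5-methoxybenzaldehyde
Conditions: BnBr (1.1 equiv), K2CO3 (1.5 equiv), DMF, rt, 12 h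
Reagents that add atoms: benzyl bromide, BrCc1ccccc1
Why: Williamson ether synthesis, in which the phenoxide generated by K2CO3 displaces bromide from benzyl bromide while the aldehyde is inert.

Step 3
Reactants: 3 3-(benzyloxy)-5-methoxybenzaldehyde; 4 methyltriphenylphosphonium bromide
Product: 6 1-(benzyloxy)-3-ethenyl-5-methoxybenzene, via methylenetriphenylphosphorane 5 (not isolated)
Conditions: 4 (1.3 equiv), KOtBu (1.25 equiv), THF, 0 °C, 30 min; then 3, 0 °C → rt
Reagents that add atoms: methyltriphenylphosphonium bromide (4), C[P+](c1ccccc1)(c1ccccc1)c1ccccc1.[Br-] (the CH2 group)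
Why: Wittig methylenation with the non-stabilised ylide converts the non-enolisable aryl aldehyde into the styrene irreversibly, driven by formation of triphenylphosphine oxide, without touching the ethers.

Step 4
Reactants: 6 1-(benzyloxy)-3-ethenyl-5-methoxybenzene
Product: 8 2-[3-(benzyloxy)-5-methoxyphenyl]ethan-1-ol, via B-alkyl-9-BBN adduct 7 (not isolated)
Conditions: 9-BBN (0.5 M in THF, 1.3 equiv), THF, 0 °C → rt, 4 h; then 3 M NaOH, 30% H2O2, 0 °C → rt
Reagents that add atoms: hydrogen peroxide, OO (the hydroxyl oxygen); 9-BBN, B1C2CCCC1CCC2 (its boron and C8H14 ring stay only in 7)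
Why: Hydroboration–oxidation, in which bulky 9-BBN places boron on the terminal carbon of the styrene with very high anti-Markovnikov selectivity and alkaline peroxide replaces boron by hydroxyl, creating no stereocentre.

Step 5
Reactants: 8 2-[3-(benzyloxy)-5-methoxyphenyl]ethan-1-ol
Product: 9 2-[3-(benzyloxy)-5-methoxyphenyl]acetaldehyde
Conditions: DMP (1.2 equiv), CH2Cl2, 0 °C → rt, 1 h; aq. Na2S2O3/NaHCO3 work-up; crude 9 used at once
Reagents that add atoms: none
Why: Dess–Martin oxidation takes the primary alcohol to the aldehyde under mild conditions without over-oxidation, and immediate use avoids self-aldol of the enolisable arylacetaldehyde.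

Step 6
Reactants: 9 2-[3-(benzyloxy)-5-methoxyphenyl]acetaldehyde; 10 allylmagnesium bromide
Product: 13 (S)-1-[3-(benzyloxy)-5-methoxyphenyl]pent-4-en-2-ol, via (−)-B-allyldiisopinocampheylborane 11 (not isolated), via diisopinocampheylborinate ester 12 (not isolated)
Conditions: (−)-Ipc2BOMe (1.5 equiv), CH2=CHCH2MgBr (10, 1.4 equiv), Et2O, 0 °C → rt, 1 h; then 9, −78 °C, 3 h; then 3 M NaOH, 30% H2O2, rt
Reagents that add atoms: allylmagnesium bromide (10), C=CC[Mg]Br (the allyl group); (−)-B-methoxydiisopinocampheylborane, COB([C@@H]1C[C@@H]2C[C@H]([C@H]1C)C2(C)C)[C@@H]1C[C@@H]2C[C@H]([C@H]1C)C2(C)C (its boron and isopinocampheyl groups stay only in 11 and 12)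
Why: Brown asymmetric allylboration (carbonyl allylation), in which the allylborane derived from (+)-α-pinene delivers allyl through a closed chair six-membered transition state to the Si face of the aldehyde, setting the new carbinol centre as S (CH2Ar outranks allyl) in about 90–95% ee before oxidative work-up frees the alcohol.

Step 7
Reactants: 13 (S)-1-[3-(benzyloxy)-5-methoxyphenyl]pent-4-en-2-ol; 14 1-dodecene
Product: 15 (S,E)-1-[3-(benzyloxy)-5-methoxyphenyl]pentadec-4-en-2-ol
Conditions: 14 (4 equiv), second-generation Grubbs catalyst RuCl2(=CHPh)(PCy3)(H2IMes) (5 mol %), 1,4-benzoquinone (10 mol %), CH2Cl2, 40 °C, 12 h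
Reagents that add atoms: 1-dodecene (14), C=CCCCCCCCCCC
Why: Olefin cross-metathesis of two unhindered terminal alkenes is driven by loss of ethylene and the excess of 14, tolerates the free alcohol and both ethers, leaves the carbinol centre untouched, and its E/Z ratio is irrelevant because the alkene is hydrogenated next.

Step 8
Reactants: 15 (S,E)-1-[3-(benzyloxy)-5-methoxyphenyl]pentadec-4-en-2-ol
Product: 16 (S)-1-(3-hydroxy-5-methoxyphenyl)pentadecan-2-ol
Conditions: H2 (1 atm), Pd/C (10 wt % Pd), EtOAc–EtOH, rt, 12 h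
Reagents that add atoms: none
Why: Catalytic hydrogenation over Pd/C saturates the disubstituted alkene and cleaves the benzyl aryl ether by hydrogenolysis in one operation, while the aryl methyl ether and the non-benzylic secondary alcohol with its S centre are untouched.

**Compound list**
1 | 3,5-dimethoxybenzaldehyde | COc1cc(C=O)cc(OC)c1 | starting material
2 | 3-hydroxy-5-methoxybenzaldehyde | COc1cc(O)cc(C=O)c1 | intermediate
3 | 3-(benzyloxy)-5-methoxybenzaldehyde | COc1cc(C=O)cc(OCc2ccccc2)c1 | intermediate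
4 | methyltriphenylphosphonium bromide | C[P+](c1ccccc1)(c1ccccc1)c1ccccc1.[Br-] | starting material
5 | methylenetriphenylphosphorane (ylide, not isolated) | C=P(c1ccccc1)(c1ccccc1)c1ccccc1 | intermediate
6 | 1-(benzyloxy)-3-ethenyl-5-methoxybenzene | C=Cc1cc(OC)cc(OCc2ccccc2)c1 | intermediate
7 | 9-{2-[3-(benzyloxy)-5-methoxyphenyl]ethyl}-9-borabicyclo[3.3.1]nonane (not isolated) | COc1cc(CCB2C3CCCC2CCC3)cc(OCc2ccccc2)c1 | intermediate
8 | 2-[3-(benzyloxy)-5-methoxyphenyl]ethan-1-ol | COc1cc(CCO)cc(OCc2ccccc2)c1 | intermediate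
9 | 2-[3-(benzyloxy)-5-methoxyphenyl]acetaldehyde | COc1cc(CC=O)cc(OCc2ccccc2)c1 | intermediate
10 | allylmagnesium bromide | C=CC[Mg]Br | starting material
11 | (−)-B-allyldiisopinocampheylborane, Ipc groups from (+)-α-pinene (not isolated) | C=CCB([C@@H]1C[C@@H]2C[C@H]([C@H]1C)C2(C)C)[C@@H]1C[C@@H]2C[C@H]([C@H]1C)C2(C)C | intermediate
12 | (S)-1-[3-(benzyloxy)-5-methoxyphenyl]pent-4-en-2-yl diisopinocampheylborinate (not isolated) | C=CC[C@H](OB([C@@H]1C[C@@H]2C[C@H]([C@H]1C)C2(C)C)[C@@H]1C[C@@H]2C[C@H]([C@H]1C)C2(C)C)Cc1cc(OC)cc(OCc2ccccc2)c1 | intermediate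
13 | (S)-1-[3-(benzyloxy)-5-methoxyphenyl]pent-4-en-2-ol | C=CC[C@H](O)Cc1cc(OC)cc(OCc2ccccc2)c1 | intermediate
14 | 1-dodecene | C=CCCCCCCCCCC | starting material
15 | (S,E)-1-[3-(benzyloxy)-5-methoxyphenyl]pentadec-4-en-2-ol (E major, minor Z isomer carried along) | CCCCCCCCCC/C=C/C[C@H](O)Cc1cc(OC)cc(OCc2ccccc2)c1 | intermediate
16 | (S)-1-(3-hydroxy-5-methoxyphenyl)pentadecan-2-ol | CCCCCCCCCCCCC[C@H](O)Cc1cc(O)cc(OC)c1 | target

**Totals**
Total step count: 8. Longest linear sequence: 8 steps (1 → 16).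

**Three steps most likely to fail, with fallbacks**

Step 5 (oxidation to the labile arylacetaldehyde; 9 may enolise, self-condense or air-oxidise on work-up). The fallback sets out from 3 and comes back to the route at 9. Aldehyde 3 undergoes a Wittig reaction with the ylide from (methoxymethyl)triphenylphosphonium chloride and KOtBu (THF, 0 °C) to give the enol ether 1-(benzyloxy)-3-methoxy-5-(2-methoxyethenyl)benzene F1 as an E/Z mixture. F1 is stable to storage and is hydrolysed with 2 M HCl in THF at rt just before the allylation to release 9. This replaces steps 3–5 and involves no oxidation.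

Step 6 (asymmetric allylation; the ee may fall short and 9 can be lost to aldol side reactions). The fallback sets out from 9 and comes back to the route at 16, and it also bypasses step 7. Aldehyde 9 is treated with chloromethyllithium generated in its presence (ICH2Cl, MeLi·LiBr, THF, −78 °C → rt) to give racemic 2-[3-(benzyloxy)-5-methoxybenzyl]oxirane F2. Jacobsen hydrolytic kinetic resolution with (R,R)-(salen)Co(OAc) (trivalent cobalt, 0.5 mol %) and H2O (0.55 equiv) at rt leaves (R)-2-[3-(benzyloxy)-5-methoxybenzyl]oxirane F3 in >99% ee. The other enantiomer is hydrolysed to (S)-3-[3-(benzyloxy)-5-methoxyphenyl]propane-1,2-diol F4, which is removed by chromatography. Opening F3 at its CH2 terminus with C12H25MgBr and CuBr·SMe2 (10 mol %) in THF at −30 °C gives (S)-1-[3-(benzyloxy)-5-methoxyphenyl]pentadecan-2-ol F5. Hydrogenolysis of F5 under the step 8 conditions gives 16.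

Step 7 (cross-metathesis; statistical homodimers and ruthenium-hydride double-bond migration could give chain-length homologues that are hard to separate). The fallback sets out from 13 and comes back to the route at 16. Alcohol 13 is benzylated (NaH, BnBr, THF–DMF, 0 °C → rt) to (S)-1-(benzyloxy)-3-[2-(benzyloxy)pent-4-en-1-yl]-5-methoxybenzene F6. Lemieux–Johnson cleavage (OsO4 2 mol %, NaIO4, 2,6-lutidine, dioxane–H2O, rt) gives (R)-3-(benzyloxy)-4-[3-(benzyloxy)-5-methoxyphenyl]butanal F7. Wittig olefination of F7 with the ylide from undecyltriphenylphosphonium bromide and NaN(SiMe3)2 (THF, −78 °C → rt) gives (S,Z)-1-(benzyloxy)-3-[2-(benzyloxy)pentadec-4-en-1-yl]-5-methoxybenzene F8 with a defined chain length. Hydrogenation of F8 over Pd/C as in step 8 saturates the alkene and removes both benzyl groups to give 16.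

**Further compounds**
F1 | step 5 | 1-(benzyloxy)-3-methoxy-5-(2-methoxyethenyl)benzene (E/Z mixture, drawn E) | CO/C=C/c1cc(OC)cc(OCc2ccccc2)c1
F2 | step 6 | rac-2-[3-(benzyloxy)-5-methoxybenzyl]oxirane | COc1cc(CC2CO2)cc(OCc2ccccc2)c1
F3 | step 6 | (R)-2-[3-(benzyloxy)-5-methoxybenzyl]oxirane | COc1cc(C[C@@H]2CO2)cc(OCc2ccccc2)c1
F4 | step 6 | (S)-3-[3-(benzyloxy)-5-methoxyphenyl]propane-1,2-diol | COc1cc(C[C@H](O)CO)cc(OCc2ccccc2)c1
F5 | step 6 | (S)-1-[3-(benzyloxy)-5-methoxyphenyl]pentadecan-2-ol | CCCCCCCCCCCCC[C@H](O)Cc1cc(OC)cc(OCc2ccccc2)c1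
F6 | step 7 | (S)-1-(benzyloxy)-3-[2-(benzyloxy)pent-4-en-1-yl]-5-methoxybenzene | C=CC[C@H](OCc1ccccc1)Cc1cc(OC)cc(OCc2ccccc2)c1
F7 | step 7 | (R)-3-(benzyloxy)-4-[3-(benzyloxy)-5-methoxyphenyl]butanal | O=CC[C@H](OCc1ccccc1)Cc1cc(OC)cc(OCc2ccccc2)c1
F8 | step 7 | (S,Z)-1-(benzyloxy)-3-[2-(benzyloxy)pentadec-4-en-1-yl]-5-methoxybenzene | CCCCCCCCCC/C=C\C[C@H](OCc1ccccc1)Cc1cc(OC)cc(OCc2ccccc2)c1
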